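The constants used here were chosen freely, and the outcome is calculated.

What is left of the first end groups at the end depends on how many second end groups are spent on something other than links.

first end groups 0.30 M; second end groups 1.00 equiv; scavenger 1.50 equiv; time 2.5 h

    first end groups + second end groups ⇌ links + released group (K1 = 1.9, k1 = 0.0087 M⁻¹ s⁻¹)
    second end groups + released group ⇌ idle adduct, settled at all times (K2 = 4.5 M⁻¹)
    scavenger + released group → scavenged by-product (k3 = 0.091 M⁻¹ s⁻¹)
    second end groups ⇌ dormant form (K4 = 1.1, k4 = 0.0019 s⁻¹)
    second end groups → decomposed reagent (k5 = 5.1 × 10⁻⁴ s⁻¹)

- part of the first end groups that has reacted at 2.5 h
- share of free second end groups in free second end groups and idle adduct together, at 2.5 h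

- for released group the idle adduct is counted in
- run time (flask): 2.5 h

We reckon by rates. At the start links form at 7.83 × 10⁻⁴ M s⁻¹. The dormant form can hold about half of the second end groups, which slows link formation, but it slows decomposition by the same factor and gives them back, so it leaves the split between the two unchanged. Return from links is small, because the full charge of scavenger takes released group at 0.0410 s⁻¹, against 0.00137 s⁻¹ for return with every first end group turned into links.

The slowing that counts is the fall of [first end groups]. In the ratio of link formation to decomposition [second end groups] cancels, and at the start this ratio is 5.12. We carry this ratio S, the instantaneous branching ratio of link formation over decomposition. Each second end group spent goes to links with a share set by S, and S falls in step with [first end groups]. Summing this for equal charges gives S_end = ln(S_start/S_end), which by trial gives 1.34, a fall by a factor of 3.83. Even then the half-life of second end groups, dormant form counted, is about 0.339 h, shorter than the run. So we commit to 73.9% reacted.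

The forecast gives 67% and >99.9%, saying “they run out with roughly two-thirds of the first end groups consumed”, which is below our figure. The simulation gives 73.1% and >99.9%.

In this flask S stood at 5.1 just after the start and at 1.4 at 2.50 h, close to our 1.34, so link formation still outran decomposition when the second end groups, the limiting reagent, were down to 0.23% of their charge. The neighbour flask charged with 0.600 equiv of second end groups falls short of the first end groups by 40.0%, so there S_end equals that shortfall times S_start plus ln(S_start/S_end), which gives 47.3%, and that neighbour flask stands at 47.3%.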